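**Plan**
- Retrosynthesis: the palmitate C–O bond is cut first, then (after adding back the C2=C3 unsaturation) the ring C2=C3 bond by ring-closing metathesis, then the C1–C2 and C3–C4 bonds (two vinyl Grignard additions), and last the C1–C6 bond (acyl chloride plus zinc homoenolate).
- Enabling feature: in the cyclohexanone ring, C2 and C3 lie between the quaternary carbinol carbon C1 and the carbonyl carbon C4, so a vinyl group on C1 and a vinyl ketone at C4 can be joined to close the ring.
- Forward: the chain is joined in steps 1–2, the first vinyl group is added with lactonisation in step 3, and the lactone is opened, silylated and vinylated in steps 4–6.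
- The only ring closes in step 7; hydrogenation, palmitoylation and desilylation follow in steps 8–10.
- Stereochemistry: the target is achiral (C1 carries two identical ring arms), so nothing has to be controlled.

Key step: step 7

Remark: every intermediate that carries a stereocenter is taken as a racemate (as a diastereomer mixture where there are two); this has no consequence for the achiral target.

Step 1
Reactants: 1 3-(benzyloxy)propanoic acid
Product: 2 3-(benzyloxy)propanoyl chloride
Conditions: (COCl)2 (1.2 equiv), DMF (cat.), CH2Cl2, 0 °C → rt; evaporate, use crude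
Reagents that add atoms: oxalyl chloride, ClC(=O)C(=O)Cl
Why: Acid chloride formation through the chloroiminium (Vilsmeier-type) species is general for aliphatic acids, runs under neutral conditions that leave the benzyl ether alone and gives only gaseous co-products, so the crude chloride can be used directly.

Step 2
Reactants: 2 3-(benzyloxy)propanoyl chloride; 3 (3-ethoxy-3-oxopropyl)zinc bromide (commercial THF solution)
Product: 4 ethyl 6-(benzyloxy)-4-oxohexanoate
Conditions: Pd(PPh3)4 (3 mol%), THF, 0 °C → rt
Reagents that add atoms: (3-ethoxy-3-oxopropyl)zinc bromide (3), CCOC(=O)CC[Zn]Br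
Why: Negishi acylation, in which zerovalent palladium inserts into the acyl C–Cl bond, the alkylzinc transmetalates and reductive elimination forms the ketone; because the organozinc adds neither to ketones nor to esters, the γ-keto ester should form without over-addition.

Step 3
Reactants: 4 ethyl 6-(benzyloxy)-4-oxohexanoate; 5 vinylmagnesium bromide
Product: 7 5-[2-(benzyloxy)ethyl]-5-ethenyloxolan-2-one (racemic), via bromomagnesium alkoxide of ethyl 6-(benzyloxy)-4-ethenyl-4-hydroxyhexanoate 6 (not isolated)
Conditions: CH2=CHMgBr (1.05 equiv), THF, −78 °C → rt; aq. NH4Cl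
Reagents that add atoms: vinylmagnesium bromide (5), C=C[Mg]Br
Why: Grignard addition in which the ketone is far more electrophilic than the ethyl ester at −78 °C, followed on warming by 5-exo-trig lactonisation of the tertiary alkoxide onto the ester (the way γ-alkyl-γ-vinyl butyrolactones arise from levulinate esters); the new quaternary carbinol center forms as a racemate.

Step 4
Reactants: 7 5-[2-(benzyloxy)ethyl]-5-ethenyloxolan-2-one
Product: 8 6-(benzyloxy)-4-ethenyl-4-hydroxy-N-methoxy-N-methylhexanamide (racemic)
Conditions: MeNHOMe·HCl (3 equiv), AlMe3 (3 equiv), CH2Cl2, 0 °C → rt; cold aq. potassium sodium tartrate; crude taken on at once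
Reagents that add atoms: N,O-dimethylhydroxylamine hydrochloride, CNOC.Cl
Why: Weinreb aminolysis of a lactone, in which the chloro(methyl)aluminium amide made in the flask adds to the lactone carbonyl and the released tertiary alkoxide stays bound to aluminium, holding the ring-open hydroxy amide until the neutral work-up.

Step 5
Reactants: 8 6-(benzyloxy)-4-ethenyl-4-hydroxy-N-methoxy-N-methylhexanamide
Product: 9 6-(benzyloxy)-4-ethenyl-N-methoxy-N-methyl-4-(triethylsilyloxy)hexanamide (racemic)
Conditions: Et3SiOTf (1.5 equiv), 2,6-lutidine (3 equiv), CH2Cl2, −78 → 0 °C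
Reagents that add atoms: triethylsilyl trifluoromethanesulfonate, CC[Si](CC)(CC)OS(=O)(=O)C(F)(F)F
Why: Silylation of a hindered tertiary alcohol with a silyl triflate and 2,6-lutidine is standard, and capping the hydroxyl closes the path back to the lactone and leaves no acidic proton for the Grignard reagent of the next step.

Step 6
Reactants: 9 6-(benzyloxy)-4-ethenyl-N-methoxy-N-methyl-4-(triethylsilyloxy)hexanamide; 5 vinylmagnesium bromide
Product: 11 8-(benzyloxy)-6-ethenyl-6-(triethylsilyloxy)oct-1-en-3-one (racemic), via tetrahedral magnesium chelate 10 (not isolated)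
Conditions: CH2=CHMgBr (2.5 equiv), THF, −20 → 0 °C; inverse quench into cold 1 M HCl/Et2O
Reagents that add atoms: vinylmagnesium bromide (5), C=C[Mg]Br
Why: Weinreb ketone synthesis, in which the five-membered magnesium chelate persists until the quench and so stops the addition at the ketone stage, while pouring into cold acid protonates the released N,O-dimethylhydroxylamine before it can add to the new enone in a conjugate fashion.

Step 7
Reactants: 11 8-(benzyloxy)-6-ethenyl-6-(triethylsilyloxy)oct-1-en-3-one
Product: 12 4-[2-(benzyloxy)ethyl]-4-(triethylsilyloxy)cyclohex-2-en-1-one (racemic)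
Conditions: second-generation Grubbs catalyst (H2IMes)(PCy3)Cl2Ru=CHPh (5 mol%), CH2Cl2 (0.005 M), 40 °C, argon sweep
Reagents that add atoms: none
Why: The ruthenium benzylidene exchanges with one terminal alkene of 11 to give a ruthenium alkylidene, which adds across the second alkene to a ruthenacyclobutane and cycloreverts to the cyclohexenone, the methylidene fragments leaving as ethylene. The closest known reaction type is ring-closing metathesis of 1,7-dienes in which one alkene is a vinyl ketone, a standard entry to cyclohex-2-enones with N-heterocyclic-carbene ruthenium catalysts. The single ring closes as a six-membered carbocycle by joining the two internal alkene carbons, so the new C2=C3 bond lies inside the ring between C1 and C4. No stereocenter is formed and the existing quaternary carbinol center is not touched. The step needs ring closure in preference to intermolecular cross-metathesis (dimers and oligomers), which is secured by high dilution, by the fully substituted C1 that folds the chain (Thorpe–Ingold effect) and by the irreversible loss of ethylene under the gas sweep. Both alkenes are monosubstituted, there is no third alkene to compete, and the electron-poor enone end and the hindered allylic ether end are both slow to homodimerise.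

Step 8
Reactants: 12 4-[2-(benzyloxy)ethyl]-4-(triethylsilyloxy)cyclohex-2-en-1-one
Product: 14 4-(2-hydroxyethyl)-4-(triethylsilyloxy)cyclohexan-1-one, via 4-[2-(benzyloxy)ethyl]-4-(triethylsilyloxy)cyclohexan-1-one 13 (not isolated)
Conditions: H2 (1 atm), 10% Pd/C, EtOAc, rt
Reagents that add atoms: none
Why: Heterogeneous catalytic hydrogenation should saturate the conjugated C2=C3 bond first and then cleave the benzyl ether by hydrogenolysis, while the aliphatic ketone and the tertiary silyl ether persist in the aprotic, neutral solvent; from here on the ring is symmetric and C1 is no longer a stereocenter.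

Step 9
Reactants: 14 4-(2-hydroxyethyl)-4-(triethylsilyloxy)cyclohexan-1-one; 15 palmitoyl chloride
Product: 16 2-[4-oxo-1-(triethylsilyloxy)cyclohexyl]ethyl hexadecanoate
Conditions: palmitoyl chloride (1.1 equiv), Et3N (1.5 equiv), DMAP (cat.), CH2Cl2, 0 °C → rt
Reagents that add atoms: palmitoyl chloride (15), CCCCCCCCCCCCCCCC(=O)Cl
Why: Acylation of a primary alcohol by an acid chloride under nucleophilic catalysis (DMAP) is fast and clean, and the only other oxygen functions are a ketone and a silyl-capped tertiary alcohol that cannot react.

Step 10
Reactants: 16 2-[4-oxo-1-(triethylsilyloxy)cyclohexyl]ethyl hexadecanoate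
Product: 17 2-(1-hydroxy-4-oxocyclohexyl)ethyl hexadecanoate (target)
Conditions: HF·pyridine, pyridine, THF, 0 °C → rt
Reagents that add atoms: none
Why: Fluoride-driven desilylation (formation of the strong Si–F bond) under buffered, non-basic conditions should free the tertiary alcohol without touching the ester or the ketone and without acid-promoted dehydration of the tertiary carbinol.

**Compound list**
1 | 3-(benzyloxy)propanoic acid | OC(=O)CCOCc1ccccc1 | starting material
2 | 3-(benzyloxy)propanoyl chloride | ClC(=O)CCOCc1ccccc1 | intermediate
3 | (3-ethoxy-3-oxopropyl)zinc bromide | CCOC(=O)CC[Zn]Br | starting material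
4 | ethyl 6-(benzyloxy)-4-oxohexanoate | CCOC(=O)CCC(=O)CCOCc1ccccc1 | intermediate
5 | vinylmagnesium bromide | C=C[Mg]Br | starting material
6 | bromomagnesium alkoxide of ethyl 6-(benzyloxy)-4-ethenyl-4-hydroxyhexanoate (racemic, not isolated) | CCOC(=O)CCC(O[Mg]Br)(C=C)CCOCc1ccccc1 | intermediate
7 | 5-[2-(benzyloxy)ethyl]-5-ethenyloxolan-2-one (racemic) | O=C1CCC(C=C)(CCOCc2ccccc2)O1 | intermediate
8 | 6-(benzyloxy)-4-ethenyl-4-hydroxy-N-methoxy-N-methylhexanamide (racemic) | CON(C)C(=O)CCC(O)(C=C)CCOCc1ccccc1 | intermediate
9 | 6-(benzyloxy)-4-ethenyl-N-methoxy-N-methyl-4-(triethylsilyloxy)hexanamide (racemic) | CON(C)C(=O)CCC(O[Si](CC)(CC)CC)(C=C)CCOCc1ccccc1 | intermediate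
10 | tetrahedral magnesium chelate: bromomagnesium salt of 8-(benzyloxy)-6-ethenyl-3-[methoxy(methyl)amino]-6-(triethylsilyloxy)oct-1-en-3-ol (diastereomer mixture, not isolated) | C=CC(O[Mg]Br)(N(C)OC)CCC(O[Si](CC)(CC)CC)(C=C)CCOCc1ccccc1 | intermediate
11 | 8-(benzyloxy)-6-ethenyl-6-(triethylsilyloxy)oct-1-en-3-one (racemic) | C=CC(=O)CCC(O[Si](CC)(CC)CC)(C=C)CCOCc1ccccc1 | intermediate
12 | 4-[2-(benzyloxy)ethyl]-4-(triethylsilyloxy)cyclohex-2-en-1-one (racemic) | O=C1C=CC(O[Si](CC)(CC)CC)(CCOCc2ccccc2)CC1 | intermediate
13 | 4-[2-(benzyloxy)ethyl]-4-(triethylsilyloxy)cyclohexan-1-one (not isolated) | O=C1CCC(O[Si](CC)(CC)CC)(CCOCc2ccccc2)CC1 | intermediate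
14 | 4-(2-hydroxyethyl)-4-(triethylsilyloxy)cyclohexan-1-one | O=C1CCC(O[Si](CC)(CC)CC)(CCO)CC1 | intermediate
15 | palmitoyl chloride (hexadecanoyl chloride) | CCCCCCCCCCCCCCCC(=O)Cl | starting material
16 | 2-[4-oxo-1-(triethylsilyloxy)cyclohexyl]ethyl hexadecanoate | CCCCCCCCCCCCCCCC(=O)OCCC1(O[Si](CC)(CC)CC)CCC(=O)CC1 | intermediate
17 | 2-(1-hydroxy-4-oxocyclohexyl)ethyl hexadecanoate | CCCCCCCCCCCCCCCC(=O)OCCC1(O)CCC(=O)CC1 | target

**Step count and risks**
Total step count: 10. Longest linear sequence: 10 steps (1 to 17); the route is fully linear.

Steps most likely to fail, riskiest first: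

First, step 7. Catalyst loading may be slow, because one alkene sits next to a fully substituted silyloxy carbon and the other is an electron-poor enone, so catalyst decay or intermolecular coupling through the enone end could outrun ring closure. The fallback keeps the C2=C3 disconnection but lowers the oxidation level at C4. It sets out from 11, which is reduced in a 1,2-fashion under Luche conditions (NaBH4, CeCl3·7H2O, MeOH, −40 °C) to 8-(benzyloxy)-6-ethenyl-6-(triethylsilyloxy)oct-1-en-3-ol F1. Its secondary allylic alcohol end is electron-rich and unhindered and should take up the ruthenium readily. Ring-closing metathesis with the same catalyst should then give 4-[2-(benzyloxy)ethyl]-4-(triethylsilyloxy)cyclohex-2-en-1-ol F2, and allylic oxidation with MnO2 in CH2Cl2 brings the route back at 12.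

Second, step 4. The ring opening may reverse: the tertiary γ-hydroxy amide can fall back to the five-membered lactone with loss of the amine during work-up or silylation. The fallback avoids the amide altogether. It sets out from 7, which is reduced with i-Bu2AlH (CH2Cl2, −78 °C) to 5-[2-(benzyloxy)ethyl]-5-ethenyloxolan-2-ol F3. Excess vinylmagnesium bromide 5 in THF opens this lactol to 3-[2-(benzyloxy)ethyl]octa-1,7-diene-3,6-diol F4. Ring-closing metathesis of this diene diol with the same ruthenium catalyst should give 1-[2-(benzyloxy)ethyl]cyclohex-2-ene-1,4-diol F5. MnO2 oxidises only the secondary allylic alcohol to 4-[2-(benzyloxy)ethyl]-4-hydroxycyclohex-2-en-1-one F6, and silylation with Et3SiOTf and 2,6-lutidine returns to the route at 12.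

Third, step 8. Hydrogenolysis of the benzyl ether may stall in ethyl acetate, and a protic solvent brought in to speed it up may strip part of the silyl ether, so that mixtures result. The fallback gives up the silyl group on purpose and relies on chemoselective acylation. It sets out from 12, which is hydrogenated over Pd/C in ethanol until alkene and benzyl ether are gone. The filtered solution is then stirred with dilute aqueous HCl to remove the remaining silyl ether, giving 4-hydroxy-4-(2-hydroxyethyl)cyclohexan-1-one F7. Palmitoyl chloride 15 with pyridine in CH2Cl2 at −20 °C should acylate only the primary hydroxyl, the tertiary one being inert under these conditions, and the route is rejoined at 17.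

**Further compounds**
F1 | step 7 | 8-(benzyloxy)-6-ethenyl-6-(triethylsilyloxy)oct-1-en-3-ol (diastereomer mixture) | C=CC(O)CCC(O[Si](CC)(CC)CC)(C=C)CCOCc1ccccc1
F2 | step 7 | 4-[2-(benzyloxy)ethyl]-4-(triethylsilyloxy)cyclohex-2-en-1-ol (diastereomer mixture) | OC1C=CC(O[Si](CC)(CC)CC)(CCOCc2ccccc2)CC1
F3 | step 4 | 5-[2-(benzyloxy)ethyl]-5-ethenyloxolan-2-ol (diastereomer mixture) | OC1CCC(C=C)(CCOCc2ccccc2)O1
F4 | step 4 | 3-[2-(benzyloxy)ethyl]octa-1,7-diene-3,6-diol (diastereomer mixture) | C=CC(O)CCC(O)(C=C)CCOCc1ccccc1
F5 | step 4 | 1-[2-(benzyloxy)ethyl]cyclohex-2-ene-1,4-diol (diastereomer mixture) | OC1C=CC(O)(CCOCc2ccccc2)CC1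
F6 | step 4 | 4-[2-(benzyloxy)ethyl]-4-hydroxycyclohex-2-en-1-one (racemic) | O=C1C=CC(O)(CCOCc2ccccc2)CC1
F7 | step 8 | 4-hydroxy-4-(2-hydroxyethyl)cyclohexan-1-one | O=C1CCC(O)(CCO)CC1
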